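**Plan**

- Retrosynthesis: the three O‑benzyl bonds and the saturated C5 side chain lead back to a C5 alkyne, cut at C5–C(sp) (Sonogashira on a C5 chloride). Ring C is then cut at O1–C8a, the C2 carbinol goes back to a ketone, and the chain is cut at C2–ring B (aryl Grignard plus Weinreb amide) and at C3–C4 (glycolate enolate plus ring A benzylic bromide); C4 itself comes from DMF.
- Forward: ring A is formylated between Br and Cl and converted into the benzylic bromide; glycolate alkylation joins C3–C4; the Weinreb amide and the ring B Grignard reagent join C2; reduction gives the anti alcohol; ring C closes; the arylalkyne is attached at C5; hydrogenation finishes.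
- Enabling feature: O1 of ring C bridges the benzylic carbon C2 and the aryl carbon C8a of ring A, while the C3 oxygen is exocyclic. Ring C can therefore be closed on the aryl side (O1–C8a) with O3 benzylated and with no bond change at the easily ionised syringyl carbinol C2.
- Stereochemistry: C3 (S) comes from the (R)‑4‑benzyloxazolidin‑2‑one auxiliary in the alkylation; C2 (R) comes from chelation‑controlled Zn(BH4)2 reduction of the (S)‑α‑benzyloxy ketone (anti). Both centres pass unchanged through ring closure and the end game.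

Key step: step 10

Remark: flavan numbering is used throughout (O1, C2, C3, C4, C4a, C5 to C8, C8a; ring A is the benzo ring, ring B the syringyl ring, ring C the pyran). A chlorine is carried at C5 as the latent anchor of the arylethyl chain, so that Br and Cl distinguish the two ortho positions of ring A and only the C8a–Br bond reacts in the ring closure.

**Step 1**
Reactants: 1 1‑bromo‑3‑chloro‑5‑methoxybenzene
Product: 3 2‑bromo‑6‑chloro‑4‑methoxybenzaldehyde, via aryllithium 2 (not isolated)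
Conditions: LiN(iPr)2 (1.1 equiv), THF, −78 °C; DMF, −78 °C; AcOH then water
Reagents that add atoms: N,N‑dimethylformamide, CN(C)C=O
Why: Directed ortho‑metalation: the amide base should remove the most acidic ring proton, the one flanked by both halogens (as in 1,3‑dihalobenzenes), and the aryllithium is formylated at −78 °C before benzyne formation can set in.

**Step 2**
Reactants: 3 2‑bromo‑6‑chloro‑4‑methoxybenzaldehyde
Product: 4 (2‑bromo‑6‑chloro‑4‑methoxyphenyl)methanol
Conditions: NaBH4, MeOH/THF, 0 °C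
Reagents that add atoms: none
Why: Borohydride reduction of an aromatic aldehyde; the aryl halides are inert.

**Step 3**
Reactants: 4 (2‑bromo‑6‑chloro‑4‑methoxyphenyl)methanol
Product: 5 1‑bromo‑2‑(bromomethyl)‑3‑chloro‑5‑methoxybenzene
Conditions: PBr3, CH2Cl2, 0 °C
Reagents that add atoms: phosphorus tribromide, BrP(Br)Br
Why: Bromination of a benzylic alcohol by SN2 displacement on its phosphite ester; the flanking halogens restrain ionisation of the para‑methoxybenzylic bromide, which is used promptly.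

**Step 4**
Reactants: 6 (R)‑4‑benzyloxazolidin‑2‑one; 7 (benzyloxy)acetyl chloride
Product: 9 (R)‑4‑benzyl‑3‑[(benzyloxy)acetyl]oxazolidin‑2‑one, via lithiated oxazolidinone 8 (not isolated)
Conditions: n‑BuLi, THF, −78 °C; then 7, −78 → 0 °C
Reagents that add atoms: none
Why: N‑Acylation of the lithiated Evans auxiliary by an acid chloride.

**Step 5**
Reactants: 9 (R)‑4‑benzyl‑3‑[(benzyloxy)acetyl]oxazolidin‑2‑one; 5 1‑bromo‑2‑(bromomethyl)‑3‑chloro‑5‑methoxybenzene
Product: 11 (R)‑4‑benzyl‑3‑[(2S)‑2‑(benzyloxy)‑3‑(2‑bromo‑6‑chloro‑4‑methoxyphenyl)propanoyl]oxazolidin‑2‑one, via sodium (Z)‑enolate 10 (not isolated)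
Conditions: NaN(SiMe3)2, THF, −78 °C; then 5 (limiting), −78 → −45 °C
Reagents that add atoms: none
Why: Evans‑type asymmetric alkylation of a glycolate imide: the chelated sodium (Z)‑enolate should be alkylated by the reactive benzylic bromide on the face away from the C4 benzyl group of the (R)‑auxiliary, setting the (S) centre that becomes C3; the minor diastereomer is removed by chromatography.

**Step 6**
Reactants: 11 alkylated imide
Product: 12 (S)‑2‑(benzyloxy)‑3‑(2‑bromo‑6‑chloro‑4‑methoxyphenyl)‑N‑methoxy‑N‑methylpropanamide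
Conditions: MeNH(OMe)·HCl, AlMe3, CH2Cl2, −15 → 0 °C; Rochelle‑salt work‑up
Reagents that add atoms: N,O‑dimethylhydroxylamine hydrochloride, CNOC.Cl
Why: Aluminium amide transamidation (Weinreb amide formation) attacks the exocyclic imide carbonyl, leaves the α‑centre untouched and returns the auxiliary.

**Step 7**
Reactants: 13 4‑bromo‑2,6‑dimethoxyphenol
Product: 14 2‑(benzyloxy)‑5‑bromo‑1,3‑dimethoxybenzene
Conditions: BnBr, K2CO3, DMF, rt
Reagents that add atoms: benzyl bromide, BrCc1ccccc1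
Why: Williamson etherification of a phenol.

**Step 8**
Reactants: 14 2‑(benzyloxy)‑5‑bromo‑1,3‑dimethoxybenzene; 12 Weinreb amide
Product: 16 (S)‑2‑(benzyloxy)‑1‑[4‑(benzyloxy)‑3,5‑dimethoxyphenyl]‑3‑(2‑bromo‑6‑chloro‑4‑methoxyphenyl)propan‑1‑one, via aryl Grignard reagent 15 (not isolated)
Conditions: Mg turnings, I2 (cat.), THF, 50 °C; then 12, THF, 0 °C; cold aq. NH4Cl
Reagents that add atoms: none
Why: Grignard addition to a Weinreb amide stops at the chelated tetrahedral adduct, so the ketone appears only on work‑up, without over‑addition or enolisation of the α‑benzyloxy centre; the ring A halides are inert to ArMgBr at 0 °C.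

**Step 9**
Reactants: 16 (S)‑α‑benzyloxy ketone
Product: 17 (1R,2S)‑2‑(benzyloxy)‑1‑[4‑(benzyloxy)‑3,5‑dimethoxyphenyl]‑3‑(2‑bromo‑6‑chloro‑4‑methoxyphenyl)propan‑1‑ol
Conditions: Zn(BH4)2, Et2O, −30 → 0 °C; aq. NH4Cl
Reagents that add atoms: none
Why: Chelation‑controlled (Cram chelate) reduction: zinc bridges the carbonyl and α‑benzyloxy oxygens and hydride enters from the side of the α‑hydrogen, which should give the anti alcohol with (R) configuration at the future C2.

**Step 10**
Reactants: 17 (1R,2S)‑anti alcohol with free C2–OH, O3 benzyl ether, Br at C8a and Cl at C5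
Product: 18 (2R,3S)‑3‑(benzyloxy)‑2‑[4‑(benzyloxy)‑3,5‑dimethoxyphenyl]‑5‑chloro‑7‑methoxychromane
Conditions: Pd(OAc)2 (5 mol %), 2‑(di‑tert‑butylphosphino)‑1,1′‑binaphthyl (6 mol %), Cs2CO3, toluene, 75 °C
Reagents that add atoms: none
Why: Palladium‑catalysed intramolecular aryl etherification (Buchwald–Hartwig type C–O coupling), known for secondary alcohols and aryl bromides giving chromans. Monoligated zerovalent palladium inserts into the C8a–Br bond, Cs2CO3 deprotonates the C2 hydroxyl, the alkoxide displaces bromide on divalent palladium to give a seven‑membered oxapalladacycle, and C–O reductive elimination forms O1–C8a. Ring C closes as a six‑membered ring by attack of the tethered oxygen on the aryl carbon (6‑exo‑type closure, realised as reductive elimination from the palladacycle). No stereocentre is formed and no bond to C2 or C3 is made or broken, so the (1R,2S) anti array should be carried over as (2R,3S) trans. Three selectivities are needed: C–Br over C–Cl insertion, secured by the much faster oxidative addition into the bromide; six‑ over five‑membered closure, secured because O3 is benzylated; and reductive elimination over β‑hydride loss from the secondary benzylic alkoxide, secured by the bulky di‑tert‑butylbiarylphosphine.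

**Step 11**
Reactants: 18 5‑chlorochromane; 19 1‑(benzyloxy)‑3‑ethynylbenzene
Product: 20 (2R,3S)‑3‑(benzyloxy)‑2‑[4‑(benzyloxy)‑3,5‑dimethoxyphenyl]‑5‑{[3‑(benzyloxy)phenyl]ethynyl}‑7‑methoxychromane
Conditions: PdCl2(MeCN)2 (3 mol %), XPhos (2‑dicyclohexylphosphino‑2′,4′,6′‑triisopropylbiphenyl, 9 mol %), Cs2CO3, MeCN, 85 °C, slow addition of 19
Reagents that add atoms: none
Why: Copper‑free Sonogashira coupling of an aryl chloride, for which the electron‑rich bulky dialkylbiarylphosphine enables oxidative addition into the C5–Cl bond; the benzyl ethers and both stereocentres are untouched.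

**Step 12**
Reactants: 20 alkynyl chromane tris‑benzyl ether
Product: 22 (2R,3S)‑2‑(4‑hydroxy‑3,5‑dimethoxyphenyl)‑5‑[2‑(3‑hydroxyphenyl)ethyl]‑7‑methoxychroman‑3‑ol (target), via bibenzyl tris‑benzyl ether 21 (not isolated)
Conditions: H2 (1 atm), 10 % Pd/C, EtOAc/MeOH, rt, stopped when debenzylation is complete
Reagents that add atoms: none
Why: Heterogeneous hydrogenation should first saturate the diarylalkyne and then hydrogenolyse the three O‑benzyl ethers, while the cyclic C2–O1 benzylic ether of a flavan survives at 1 atm and C2 and C3 are not involved.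

**Compound list**

1 | 1‑bromo‑3‑chloro‑5‑methoxybenzene | COc1cc(Cl)cc(Br)c1 | starting material
2 | (2‑bromo‑6‑chloro‑4‑methoxyphenyl)lithium | [Li]c1c(Cl)cc(OC)cc1Br | intermediate
3 | 2‑bromo‑6‑chloro‑4‑methoxybenzaldehyde | COc1cc(Cl)c(C=O)c(Br)c1 | intermediate
4 | (2‑bromo‑6‑chloro‑4‑methoxyphenyl)methanol | COc1cc(Cl)c(CO)c(Br)c1 | intermediate
5 | 1‑bromo‑2‑(bromomethyl)‑3‑chloro‑5‑methoxybenzene | COc1cc(Cl)c(CBr)c(Br)c1 | intermediate
6 | (R)‑4‑benzyloxazolidin‑2‑one | O=C1N[C@H](Cc2ccccc2)CO1 | starting material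
7 | (benzyloxy)acetyl chloride | O=C(Cl)COCc1ccccc1 | starting material
8 | N‑lithio‑(R)‑4‑benzyloxazolidin‑2‑one | [Li]N1[C@H](Cc2ccccc2)COC1=O | intermediate
9 | (R)‑4‑benzyl‑3‑[(benzyloxy)acetyl]oxazolidin‑2‑one | O=C(COCc1ccccc1)N1[C@H](Cc2ccccc2)COC1=O | intermediate
10 | sodium (Z)‑enolate of 9 | [Na+].[O-]/C(=C\OCc1ccccc1)N1[C@H](Cc2ccccc2)COC1=O | intermediate
11 | (R)‑4‑benzyl‑3‑[(2S)‑2‑(benzyloxy)‑3‑(2‑bromo‑6‑chloro‑4‑methoxyphenyl)propanoyl]oxazolidin‑2‑one | COc1cc(Cl)c(C[C@H](OCc2ccccc2)C(=O)N2[C@H](Cc3ccccc3)COC2=O)c(Br)c1 | intermediate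
12 | (S)‑2‑(benzyloxy)‑3‑(2‑bromo‑6‑chloro‑4‑methoxyphenyl)‑N‑methoxy‑N‑methylpropanamide | COc1cc(Cl)c(C[C@H](OCc2ccccc2)C(=O)N(C)OC)c(Br)c1 | intermediate
13 | 4‑bromo‑2,6‑dimethoxyphenol | COc1cc(Br)cc(OC)c1O | starting material
14 | 2‑(benzyloxy)‑5‑bromo‑1,3‑dimethoxybenzene | COc1cc(Br)cc(OC)c1OCc1ccccc1 | intermediate
15 | [4‑(benzyloxy)‑3,5‑dimethoxyphenyl]magnesium bromide | COc1cc([Mg]Br)cc(OC)c1OCc1ccccc1 | intermediate
16 | (S)‑2‑(benzyloxy)‑1‑[4‑(benzyloxy)‑3,5‑dimethoxyphenyl]‑3‑(2‑bromo‑6‑chloro‑4‑methoxyphenyl)propan‑1‑one | COc1cc(Cl)c(C[C@H](OCc2ccccc2)C(=O)c2cc(OC)c(OCc3ccccc3)c(OC)c2)c(Br)c1 | intermediate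
17 | (1R,2S)‑2‑(benzyloxy)‑1‑[4‑(benzyloxy)‑3,5‑dimethoxyphenyl]‑3‑(2‑bromo‑6‑chloro‑4‑methoxyphenyl)propan‑1‑ol | COc1cc(Cl)c(C[C@H](OCc2ccccc2)[C@H](O)c2cc(OC)c(OCc3ccccc3)c(OC)c2)c(Br)c1 | intermediate
18 | (2R,3S)‑3‑(benzyloxy)‑2‑[4‑(benzyloxy)‑3,5‑dimethoxyphenyl]‑5‑chloro‑7‑methoxychromane | COc1cc(Cl)c2c(c1)O[C@H](c1cc(OC)c(OCc3ccccc3)c(OC)c1)[C@@H](OCc1ccccc1)C2 | intermediate
19 | 1‑(benzyloxy)‑3‑ethynylbenzene | C#Cc1cccc(OCc2ccccc2)c1 | starting material
20 | (2R,3S)‑3‑(benzyloxy)‑2‑[4‑(benzyloxy)‑3,5‑dimethoxyphenyl]‑5‑{[3‑(benzyloxy)phenyl]ethynyl}‑7‑methoxychromane | COc1cc(C#Cc2cccc(OCc3ccccc3)c2)c2c(c1)O[C@H](c1cc(OC)c(OCc3ccccc3)c(OC)c1)[C@@H](OCc1ccccc1)C2 | intermediate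
21 | (2R,3S)‑3‑(benzyloxy)‑2‑[4‑(benzyloxy)‑3,5‑dimethoxyphenyl]‑5‑{2‑[3‑(benzyloxy)phenyl]ethyl}‑7‑methoxychromane | COc1cc(CCc2cccc(OCc3ccccc3)c2)c2c(c1)O[C@H](c1cc(OC)c(OCc3ccccc3)c(OC)c1)[C@@H](OCc1ccccc1)C2 | intermediate
22 | (2R,3S)‑2‑(4‑hydroxy‑3,5‑dimethoxyphenyl)‑5‑[2‑(3‑hydroxyphenyl)ethyl]‑7‑methoxychroman‑3‑ol | COc1cc(CCc2cccc(O)c2)c2c(c1)O[C@H](c1cc(OC)c(O)c(OC)c1)[C@@H](O)C2 | target

**Step count**

Total step count: 12.
Longest linear sequence: 10 steps (from 1 through steps 1, 2, 3, 5, 6, 8, 9, 10, 11 and 12 to 22).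

**Steps most likely to fail**

Step 10. β‑Hydride elimination from the palladium alkoxide may outrun C–O reductive elimination, which would oxidise the C2 carbinol to the ketone level and reduce the C8a–Br bond; the catalyst may also stall on the hindered benzylic alkoxide. The fallback sets out from 17 and returns directly at 18 by an Ullmann‑type closure: CuI (10 mol %), 3,4,7,8‑tetramethyl‑1,10‑phenanthroline, Cs2CO3, toluene, 110 °C. Copper alkoxides have no comparably easy β‑hydride pathway, the copper catalyst should engage C–Br in preference to C–Cl, and the same O1–C8a bond is formed with retention at C2. This fallback makes no new compound (F0).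

Step 11. Oxidative addition into the electron‑rich, ortho‑substituted C5–Cl bond may be slow, so that base‑induced oligomerisation of the arylacetylene consumes 19 first. The fallback sets out from 18 and 19 and uses a Suzuki–Miyaura coupling. Alkyne 19 is hydroborated with pinacolborane (Cp2Zr(H)Cl cat., Et3N) to give (E)‑2‑{2‑[3‑(benzyloxy)phenyl]ethenyl}‑4,4,5,5‑tetramethyl‑1,3,2‑dioxaborolane F1. This is coupled with 18 (Pd(OAc)2, 2‑dicyclohexylphosphino‑2′,6′‑dimethoxybiphenyl, K3PO4, toluene/water, 90 °C) to give the (E)‑5‑styryl chromane tris‑benzyl ether F2. Hydrogenation of the stilbene under the conditions of step 12 comes back to the route at 21 and proceeds on to 22.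

Step 5. The glycolate sodium enolate may decompose before SN2 attack at a benzylic carbon flanked by two ortho halogens is complete, and warming to force conversion would erode facial selectivity. The fallback sets out from 1, takes C3 from the chiral pool and returns at 12. Aryllithium 2, generated as in step 1, is transmetalated with MgBr2·OEt2 and opens (S)‑glycidyl trityl ether at its terminal carbon under CuI catalysis (−40 → −10 °C) to give (S)‑1‑(2‑bromo‑6‑chloro‑4‑methoxyphenyl)‑3‑(trityloxy)propan‑2‑ol F3. O‑Benzylation (NaH, BnBr, n‑Bu4NI, THF) gives the benzyl ether F4. Detritylation (TsOH·H2O, MeOH/CH2Cl2) gives (S)‑2‑(benzyloxy)‑3‑(2‑bromo‑6‑chloro‑4‑methoxyphenyl)propan‑1‑ol F5. Oxidation (TEMPO cat., PhI(OAc)2, MeCN/water) gives (S)‑2‑(benzyloxy)‑3‑(2‑bromo‑6‑chloro‑4‑methoxyphenyl)propanoic acid F6. Amide coupling with MeNH(OMe)·HCl (EDC·HCl, HOBt, iPr2NEt, CH2Cl2) then delivers 12.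

**Further compounds**

F0 | step 10 | none | none
F1 | step 11 | (E)‑2‑{2‑[3‑(benzyloxy)phenyl]ethenyl}‑4,4,5,5‑tetramethyl‑1,3,2‑dioxaborolane | CC1(C)OB(/C=C/c2cccc(OCc3ccccc3)c2)OC1(C)C
F2 | step 11 | (2R,3S)‑3‑(benzyloxy)‑2‑[4‑(benzyloxy)‑3,5‑dimethoxyphenyl]‑5‑{(E)‑2‑[3‑(benzyloxy)phenyl]ethenyl}‑7‑methoxychromane | COc1cc(/C=C/c2cccc(OCc3ccccc3)c2)c2c(c1)O[C@H](c1cc(OC)c(OCc3ccccc3)c(OC)c1)[C@@H](OCc1ccccc1)C2
F3 | step 5 | (S)‑1‑(2‑bromo‑6‑chloro‑4‑methoxyphenyl)‑3‑(trityloxy)propan‑2‑ol | COc1cc(Cl)c(C[C@H](O)COC(c2ccccc2)(c2ccccc2)c2ccccc2)c(Br)c1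
F4 | step 5 | (S)‑1‑bromo‑2‑[2‑(benzyloxy)‑3‑(trityloxy)propyl]‑3‑chloro‑5‑methoxybenzene | COc1cc(Cl)c(C[C@H](OCc2ccccc2)COC(c2ccccc2)(c2ccccc2)c2ccccc2)c(Br)c1
F5 | step 5 | (S)‑2‑(benzyloxy)‑3‑(2‑bromo‑6‑chloro‑4‑methoxyphenyl)propan‑1‑ol | COc1cc(Cl)c(C[C@H](OCc2ccccc2)CO)c(Br)c1
F6 | step 5 | (S)‑2‑(benzyloxy)‑3‑(2‑bromo‑6‑chloro‑4‑methoxyphenyl)propanoic acid | COc1cc(Cl)c(C[C@H](OCc2ccccc2)C(=O)O)c(Br)c1
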